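The earlier runs and the new flask are simulated for an exercise; scatter was added.

The left-handed product stood to the right-handed product at 2.27 on the summed readings of the north-east run, so I gave the left-handed product 69.4% of whatever reacted.

- north-east: left-handed substrate 0.020 M; right-handed substrate 0.020 M; gas 4 mM (held); the very flask that is asked about, followed so far
- flask: left-handed substrate 0.020 M; gas 4.0 mM (held); right-handed substrate 0.020 M; time 80 min

north-east run (percent of the left-handed substrate and right-handed substrate together charged)

| time / min | left-handed product / % | right-handed product / % | left-handed substrate / % |
|---|---|---|---|
| 2.50 | 10.9 | 4.6 | 39.9 |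
| 4.00 | 19.6 | 8.9 | 35.0 |
| 6.00 | 25.5 | 11.0 | 29.4 |
| 10.0 | 40.7 | 17.6 | 19.3 |
| 15.0 | 54.5 | 23.5 | 11.0 |
| 20.0 | 58.6 | 25.3 | 6.3 |
| 30.0 | 67.3 | 31.0 | 0.4 |

(scatter of a reading: 1 percentage point)

- reagent is single-handed; left-handed substrate and right-handed substrate are mirror images of each other, charged as a racemate, each of them at the stated concentration
- at the start none of the gas is in solution
- the reaction counts as stopped when no species that holds the left-handed substrate and right-handed substrate together changes by six tenths of a point or more over the second half of the time
- the handed part of reagent does not stay in what it makes, so the products of the two hands are mirror images too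

* the state of affairs at 80 min: stopped, and by what, or still going (all of the left-handed substrate has reacted / forward and back rates have come level / it is still moving)
* left-handed product at 80 min, in percent of the left-handed substrate and right-handed substrate together charged
* right-handed product at 80 min, in percent of the left-handed substrate and right-handed substrate together charged

I reckoned by counting half-lives, using the half-life of the left-handed substrate read from this run between 2.50 min and 15.0 min, 6.72 min. That is a two-point average over the stretch, 0.103 min⁻¹ of what stands, and I carried it forward as if it were constant, which was my assumption and not something the readings showed. The left-handed product crosses it between 6.00 min and 10.0 min. The balance at 15.0 min leaves 22.0% for both substrates, so I took them as level. My count then brought the left-handed product to half of the charge at 12.7 min, which needs racemisation. From the last reading I counted 7.44 half-lives to 80 min, leaving 0.00231%. At 40.0 min I expected 0.143% of each substrate, too little to count as moving. My level was therefore 69.4% and 30.6%.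

The forecast was all of the left-handed substrate has reacted, with 69.8% (68% to 71.5%) and 30.2% (28.5% to 32%), slightly apart from my level: “By 80 min the substrate is gone, leaving about 70 and 30.”

The flask gave all of the left-handed substrate has reacted, with 68.6% and 31.4%.

    left-handed substrate ⇌ right-handed substrate (k = 0.00579 s⁻¹)
    gas ⇌ reagent, rate k2*(csat - [reagent]) (kL = 0.0258 s⁻¹)
    reagent + left-handed substrate → left-handed product (k = 1.21 L mol⁻¹ s⁻¹)
    reagent ⇌ dormant form (K = 27.3, k = 0.00900 s⁻¹)
    reagent + right-handed substrate → right-handed product (k = 0.493 L mol⁻¹ s⁻¹)

In this flask reagent took up both substrates, which stood at 23.8% and 26.8% at 8.00 min. By 40.0 min they stood at 0.247% and 0.303%, and dormant form then grew from 0.0413 M to 0.0713 M while the products stayed near their level. My count had put the left-handed substrate lower there. The left-handed product stood 5 points off its answer at 23.3 min.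

For a reading of the same flask at 20 min, 2.60 half-lives from 2.50 min give 6.57% of each substrate and 60.3% of left-handed product. That flask held 5.45% of left-handed substrate and 60.6% of left-handed product.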